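## Retrosynthetic overview

1. Feature: once O5 and O5'' carry methyl groups, ring A is the 3,5-dimethoxyphenyl ether of O1 and ring A'' is the 4-aryloxy-3,5-dimethoxyphenyl ether of O1''. In each ring the two carbons ortho to that ether oxygen (future C4a/C8 and C4a''/C8'') are interchangeable, so the aryl-carbonyl bonds need no regiochemical decision.
2. Endgame: O4'''-H comes from an acetate, and O5-H and O5''-H come from chelation-directed demethylation. C4-C4a and C4''-C4a'' are then cut together, opening rings C and C'' to an (S,S)-bis(3-aryl-3-aryloxypropanoic acid).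
3. O1-C2 and O1''-C2'' come from two inverting Mitsunobu etherifications of (R)-tert-butyl 3-aryl-3-hydroxypropanoates. These are made by asymmetric transfer hydrogenation of beta-keto esters, so both stereocentres exist before any ring closes.
4. The C4'-O-C6'' diaryl ether is made first, by SNAr on 4-fluorobenzonitrile. A bromine on ring A'' stands in for O1'' until the first Mitsunobu is over, so the phenol and carbinol of the central piece never coexist.
5. Ring order: the four benzene rings are bought, and pyranone rings C and C'' are formed last, both in one operation.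

Key step: step 10

Assumption: locants follow biflavonoid usage (unit I = rings A, C, B; unit II = rings A'', C'', B'''; linkage C4'-O-C6''), and compounds 1, 2, 4, 8, 12 and 13 are taken as commercial.

## Route

Step 1
Reactants: 1 4-bromo-2,6-dimethoxyphenol; 2 4-fluorobenzonitrile
Product: 3 4-(4-bromo-2,6-dimethoxyphenoxy)benzonitrile
Conditions: K2CO3, DMSO, N2, 110 °C
Reagents that add atoms: none
Why: SNAr, in which the para-cyano group stabilises the Meisenheimer adduct enough for the hindered 2,6-dimethoxyphenoxide to displace fluoride, neither partner has an enolisable ketone or an aldehyde that could condense under hot carbonate, and the unactivated C-Br bond stays as the later site of O1''.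

Step 2
Reactants: 3 4-(4-bromo-2,6-dimethoxyphenoxy)benzonitrile; 4 tert-butyl bromoacetate
Product: 6 tert-butyl 3-[4-(4-bromo-2,6-dimethoxyphenoxy)phenyl]-3-oxopropanoate, via Blaise enamino ester 5 (not isolated)
Conditions: Zn dust (MsOH-activated), THF, reflux, slow addition of 4; then 1 M HCl, THF, rt
Reagents that add atoms: water, O
Why: Blaise reaction, in which the zinc enolate formed from 4 adds to the nitrile carbon and brief dilute acid hydrolyses enamino ester 5 to the beta-keto ester, installing C3 and C4 with the acid-labile ester without strong base, while zinc dust does not insert into the aryl bromide in THF.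

Step 3
Reactants: 6 tert-butyl 3-[4-(4-bromo-2,6-dimethoxyphenoxy)phenyl]-3-oxopropanoate
Product: 7 tert-butyl (3R)-3-[4-(4-bromo-2,6-dimethoxyphenoxy)phenyl]-3-hydroxypropanoate
Conditions: RuCl[(R,R)-TsDPEN](p-cymene) (1 mol %), HCO2H/Et3N 5:2, EtOAc, 30 °C
Reagents that add atoms: none
Why: Noyori-Ikariya asymmetric transfer hydrogenation, in which the aryl group sits under the eta6-arene of the catalyst (CH/pi contact) in the outer-sphere transition state, so the (R,R)-catalyst should deliver hydride in the same sense as for acetophenone to (R)-1-phenylethanol and set the (R)-carbinol (priorities OH > aryl > CH2CO2tBu), and the alcohol-free medium at 30 °C avoids solvolysis of the electron-rich benzylic alcohol.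

Step 4
Reactants: 7 tert-butyl (3R)-3-[4-(4-bromo-2,6-dimethoxyphenoxy)phenyl]-3-hydroxypropanoate; 8 3,5-dimethoxyphenol
Product: 9 tert-butyl (3S)-3-[4-(4-bromo-2,6-dimethoxyphenoxy)phenyl]-3-(3,5-dimethoxyphenoxy)propanoate
Conditions: PPh3, DIAD, toluene, -20 to 0 °C
Reagents that add atoms: none
Why: Mitsunobu etherification, in which the oxyphosphonium salt of 7 is displaced by the phenoxide of 8 in an SN2 step with inversion ((R) to (S), CIP order unchanged), which sets C2, while the non-polar solvent, low temperature and electron-withdrawing CH2CO2tBu group disfavour ionisation and the bromine in place of a free phenol excludes self-etherification.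

Step 5
Reactants: 9 tert-butyl (3S)-3-[4-(4-bromo-2,6-dimethoxyphenoxy)phenyl]-3-(3,5-dimethoxyphenoxy)propanoate
Product: 11 tert-butyl (3S)-3-(3,5-dimethoxyphenoxy)-3-[4-(4-hydroxy-2,6-dimethoxyphenoxy)phenyl]propanoate, via pinacol boronate 10 (not isolated)
Conditions: B2pin2, Pd(dppf)Cl2 (5 mol %), KOAc, 1,4-dioxane, 85 °C; filter; then 30% H2O2, aq NaHCO3, THF, 0 °C
Reagents that add atoms: bis(pinacolato)diboron, CC1(C)OB(OC1(C)C)B1OC(C)(C)C(C)(C)O1 (boryl group of 10 only); hydrogen peroxide, OO (phenol oxygen of 11)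
Why: Miyaura borylation followed by ipso-oxidation of the aryl boronate (1,2-aryl shift from boron to oxygen), in which acetate is far too weak a base to start beta-elimination of the aryloxy group and the buffered peroxide at 0 °C converts C-B into C-OH without touching C2 or the tert-butyl ester.

Step 6
Reactants: 12 4-acetoxybenzoic acid; 13 mono-tert-butyl malonate
Product: 16 tert-butyl 3-(4-acetoxyphenyl)-3-oxopropanoate, via 4-acetoxybenzoyl chloride 14 (not isolated), via acylmalonic half ester 15 (not isolated)
Conditions: (COCl)2, DMF (cat.), CH2Cl2, 0 °C to rt, evaporate; then 13, MgCl2, Et3N, MeCN, 0 °C to rt; 10% aq citric acid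
Reagents that add atoms: oxalyl chloride, O=C(Cl)C(=O)Cl (chlorine of 14 only)
Why: Acid chloride formation and C-acylation of the magnesium enolate of a malonic half ester with loss of CO2 (Masamune-Brooks type beta-keto ester synthesis), in which the soft chelated enolate and triethylamine should leave the phenolic acetate intact, something a strong-base carboxylation of an acetophenone enolate could not do.

Step 7
Reactants: 16 tert-butyl 3-(4-acetoxyphenyl)-3-oxopropanoate
Product: 17 tert-butyl (3R)-3-(4-acetoxyphenyl)-3-hydroxypropanoate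
Conditions: RuCl[(R,R)-TsDPEN](p-cymene) (1 mol %), HCO2H/Et3N 5:2, EtOAc, 25 °C
Reagents that add atoms: none
Why: Noyori-Ikariya asymmetric transfer hydrogenation with the same aryl/eta6-arene control as in step 3, so the (R,R)-catalyst should set the (R)-carbinol, and the absence of an alcoholic solvent and of mineral acid spares the aryl acetate, which hot acidic methanol under a pressure hydrogenation would solvolyse.

Step 8
Reactants: 11 tert-butyl (3S)-3-(3,5-dimethoxyphenoxy)-3-[4-(4-hydroxy-2,6-dimethoxyphenoxy)phenyl]propanoate; 17 tert-butyl (3R)-3-(4-acetoxyphenyl)-3-hydroxypropanoate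
Product: 18 tert-butyl (3S)-3-(4-acetoxyphenyl)-3-{4-[4-((1S)-3-tert-butoxy-1-(3,5-dimethoxyphenoxy)-3-oxopropyl)phenoxy]-3,5-dimethoxyphenoxy}propanoate
Conditions: PPh3, DIAD, 17 in excess, toluene/THF, 0 °C to rt
Reagents that add atoms: none
Why: Mitsunobu etherification with SN2 inversion at the carbinol carbon of 17 ((R) to (S)), which sets C2'', where the electron-poor 4-acetoxyphenyl group suppresses ionisation, the ring A'' phenol has two free ortho positions, and any minor enantiomer of either fragment ends up in a separable diastereomer.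

Step 9
Reactants: 18 the (S,S)-di-tert-butyl ester
Product: 20 (3S)-3-(4-acetoxyphenyl)-3-{4-[4-((1S)-2-carboxy-1-(3,5-dimethoxyphenoxy)ethyl)phenoxy]-3,5-dimethoxyphenoxy}propanoic acid, via bis(trimethylsilyl) ester 19 (not isolated)
Conditions: TMSOTf (6 equiv), 2,6-lutidine (9 equiv), CH2Cl2, 0 °C to rt; then aq citric acid (pH 4), 0 °C
Reagents that add atoms: trimethylsilyl triflate, C[Si](C)(C)OS(=O)(=O)C(F)(F)F (silyl groups of 19 only)
Why: Silyl triflate-mediated tert-butyl ester cleavage, in which TMSOTf silylates the ester carbonyl oxygen, lutidine takes the proton as isobutene leaves and the silyl esters 19 hydrolyse at work-up, so a buffered aprotic medium of the kind that p-alkoxybenzyl ethers tolerate replaces neat protic acid that could ionise the 4-aryloxybenzylic C2-O1 bond, and base (E1cB loss of aryloxide, acetate cleavage) is avoided altogether.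

Step 10
Reactants: 20 the (S,S)-bis(3-aryl-3-aryloxypropanoic acid)
Product: 22 (2S,2''S)-4'''-O-acetyl-5,7,5'',7''-tetra-O-methyl-2,3,2'',3''-tetrahydrohinokiflavone, via bis(acyl trifluoroacetate) 21 (not isolated)
Conditions: (CF3CO)2O (5 equiv), CH2Cl2 (0.01 M), 0 °C (to rt only if the second closure lags); poured into cold aq NaHCO3
Reagents that add atoms: trifluoroacetic anhydride, O=C(OC(=O)C(F)(F)F)C(F)(F)F (trifluoroacetyl groups of 21 only)
Why: TFAA exchanges with both carboxyl groups to give the bis(acyl trifluoroacetate) 21, and each acyl carbon, as the mixed anhydride or after ionisation to the acylium ion, is attacked by the ring carbon ortho to the ether oxygen of its own arm, after which loss of the ring proton restores aromaticity. The closest known reaction is the intramolecular Friedel-Crafts acylation of 3-aryloxypropanoic acids to chroman-4-ones through mixed trifluoroacetic anhydrides, here run twice in one flask. Ring C closes through C4-C4a and ring C'' through C4''-C4a'', each 6-exo-trig at the acyl carbon (formally 6-exo-dig for a free acylium ion) with the arene C4a=C8a bond inside the new ring. No stereocentre is created; C2 and C2'' were fixed in steps 4 and 8 and only have to be retained, which requires acylation to be faster than acid-induced heterolysis of the benzylic C2-O1 and C2''-O1'' bonds. That margin should come from the attacked carbons lying ortho, ortho and para to three oxygen donors (closure at 0 °C in dilute CH2Cl2 with no acid beyond the TFA released), from the carbonyl group beta to each benzylic carbon, and from the electron-poor 4-acetoxyphenyl group at C2''. Regiochemistry needs no control because the two ortho carbons of ring A and of ring A'' are equivalent by local symmetry and the para carbon of ring A is out of reach, while five-membered closure onto ring B or B''' (indanone) cannot compete since their ortho carbons are meta to the ring oxygen.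

Step 11
Reactants: 22 (2S,2''S)-4'''-O-acetyl-5,7,5'',7''-tetra-O-methyl-2,3,2'',3''-tetrahydrohinokiflavone
Product: 24 (2S,2''S)-4'''-O-acetyl-7,7''-di-O-methyl-2,3,2'',3''-tetrahydrohinokiflavone, via bis(dichloroboryl) chelate 23 (not isolated)
Conditions: BCl3 (1 M in CH2Cl2, 5 equiv), CH2Cl2, -78 to -10 °C; then cold 1 M HCl/THF
Reagents that add atoms: boron trichloride, ClB(Cl)Cl (BCl2 groups of 23 only)
Why: Chelation-directed aryl methyl ether cleavage, in which BCl3 bridges each C4=O/5-OMe pair, chloride removes the methyl group from the activated oxygen and the six-membered boron chelates 23 are hydrolysed at work-up, while the 7- and 7''-OMe groups, the diaryl ether and the acetate lack such a chelate and the sub-zero temperature should keep both pyranone rings closed so that C2 and C2'' are retained.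

Step 12
Reactants: 24 (2S,2''S)-4'''-O-acetyl-7,7''-di-O-methyl-2,3,2'',3''-tetrahydrohinokiflavone
Product: 25 (2S,2''S)-7,7''-di-O-methyltetrahydrohinokiflavone
Conditions: HCl (0.2 M) in MeOH/CH2Cl2, 0 °C to rt
Reagents that add atoms: none
Why: Acid-catalysed transesterification (methanolysis) of the phenolic acetate, chosen because flavanones epimerise through base-induced opening to the chalcone whereas dilute acid at room temperature should leave C2, C2'', the aryl methyl ethers and the chelated 5-hydroxy ketones unchanged.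

## Compound list

1 | 4-bromo-2,6-dimethoxyphenol | COc1cc(Br)cc(OC)c1O | starting material
2 | 4-fluorobenzonitrile | N#Cc1ccc(F)cc1 | starting material
3 | 4-(4-bromo-2,6-dimethoxyphenoxy)benzonitrile | N#Cc1ccc(Oc2c(OC)cc(Br)cc2OC)cc1 | intermediate
4 | tert-butyl bromoacetate | CC(C)(C)OC(=O)CBr | starting material
5 | tert-butyl (Z)-3-amino-3-[4-(4-bromo-2,6-dimethoxyphenoxy)phenyl]prop-2-enoate (Blaise enamino ester, in the flask as its bromozinc salt; not isolated) | CC(C)(C)OC(=O)/C=C(\N)c1ccc(Oc2c(OC)cc(Br)cc2OC)cc1 | intermediate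
6 | tert-butyl 3-[4-(4-bromo-2,6-dimethoxyphenoxy)phenyl]-3-oxopropanoate | CC(C)(C)OC(=O)CC(=O)c1ccc(Oc2c(OC)cc(Br)cc2OC)cc1 | intermediate
7 | tert-butyl (3R)-3-[4-(4-bromo-2,6-dimethoxyphenoxy)phenyl]-3-hydroxypropanoate | CC(C)(C)OC(=O)C[C@@H](O)c1ccc(Oc2c(OC)cc(Br)cc2OC)cc1 | intermediate
8 | 3,5-dimethoxyphenol | COc1cc(O)cc(OC)c1 | starting material
9 | tert-butyl (3S)-3-[4-(4-bromo-2,6-dimethoxyphenoxy)phenyl]-3-(3,5-dimethoxyphenoxy)propanoate | COc1cc(OC)cc(O[C@H](c2ccc(Oc3c(OC)cc(Br)cc3OC)cc2)CC(=O)OC(C)(C)C)c1 | intermediate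
10 | pinacol boronate of 9 (Bpin in place of Br; not isolated) | COc1cc(OC)cc(O[C@H](c2ccc(Oc3c(OC)cc(B4OC(C)(C)C(C)(C)O4)cc3OC)cc2)CC(=O)OC(C)(C)C)c1 | intermediate
11 | tert-butyl (3S)-3-(3,5-dimethoxyphenoxy)-3-[4-(4-hydroxy-2,6-dimethoxyphenoxy)phenyl]propanoate | COc1cc(OC)cc(O[C@H](c2ccc(Oc3c(OC)cc(O)cc3OC)cc2)CC(=O)OC(C)(C)C)c1 | intermediate
12 | 4-acetoxybenzoic acid | CC(=O)Oc1ccc(C(=O)O)cc1 | starting material
13 | mono-tert-butyl malonate (3-tert-butoxy-3-oxopropanoic acid) | CC(C)(C)OC(=O)CC(=O)O | starting material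
14 | 4-acetoxybenzoyl chloride (not isolated) | CC(=O)Oc1ccc(C(=O)Cl)cc1 | intermediate
15 | 2-(4-acetoxybenzoyl)-3-tert-butoxy-3-oxopropanoic acid (racemic and configurationally labile, in the flask as magnesium chelate; not isolated) | CC(=O)Oc1ccc(C(=O)C(C(=O)O)C(=O)OC(C)(C)C)cc1 | intermediate
16 | tert-butyl 3-(4-acetoxyphenyl)-3-oxopropanoate | CC(=O)Oc1ccc(C(=O)CC(=O)OC(C)(C)C)cc1 | intermediate
17 | tert-butyl (3R)-3-(4-acetoxyphenyl)-3-hydroxypropanoate | CC(C)(C)OC(=O)C[C@@H](O)c1ccc(OC(C)=O)cc1 | intermediate
18 | (S,S)-di-tert-butyl ester of 20 | COc1cc(OC)cc(O[C@H](c2ccc(Oc3c(OC)cc(O[C@H](c4ccc(OC(C)=O)cc4)CC(=O)OC(C)(C)C)cc3OC)cc2)CC(=O)OC(C)(C)C)c1 | intermediate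
19 | (S,S)-bis(trimethylsilyl) ester of 20 (not isolated) | COc1cc(OC)cc(O[C@H](c2ccc(Oc3c(OC)cc(O[C@H](c4ccc(OC(C)=O)cc4)CC(=O)O[Si](C)(C)C)cc3OC)cc2)CC(=O)O[Si](C)(C)C)c1 | intermediate
20 | (S,S)-bis(3-aryl-3-aryloxypropanoic acid), precursor of the key step | COc1cc(OC)cc(O[C@H](c2ccc(Oc3c(OC)cc(O[C@H](c4ccc(OC(C)=O)cc4)CC(=O)O)cc3OC)cc2)CC(=O)O)c1 | intermediate
21 | (S,S)-bis(acyl trifluoroacetate) of 20 (not isolated) | COc1cc(OC)cc(O[C@H](c2ccc(Oc3c(OC)cc(O[C@H](c4ccc(OC(C)=O)cc4)CC(=O)OC(=O)C(F)(F)F)cc3OC)cc2)CC(=O)OC(=O)C(F)(F)F)c1 | intermediate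
22 | (2S,2''S)-4'''-O-acetyl-5,7,5'',7''-tetra-O-methyl-2,3,2'',3''-tetrahydrohinokiflavone | COc1cc(OC)c2c(c1)O[C@H](c1ccc(Oc3c(OC)cc4c(c3OC)C(=O)C[C@@H](c3ccc(OC(C)=O)cc3)O4)cc1)CC2=O | intermediate
23 | 5,5''-bis(O-dichloroboryl) chelate of 24 (O to B dative bonds from C4=O and C4''=O not drawn; not isolated) | COc1cc(OB(Cl)Cl)c2c(c1)O[C@H](c1ccc(Oc3c(OC)cc4c(c3OB(Cl)Cl)C(=O)C[C@@H](c3ccc(OC(C)=O)cc3)O4)cc1)CC2=O | intermediate
24 | (2S,2''S)-4'''-O-acetyl-7,7''-di-O-methyl-2,3,2'',3''-tetrahydrohinokiflavone | COc1cc(O)c2c(c1)O[C@H](c1ccc(Oc3c(OC)cc4c(c3O)C(=O)C[C@@H](c3ccc(OC(C)=O)cc3)O4)cc1)CC2=O | intermediate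
25 | (2S,2''S)-7,7''-di-O-methyltetrahydrohinokiflavone | COc1cc(O)c2c(c1)O[C@H](c1ccc(Oc3c(OC)cc4c(c3O)C(=O)C[C@@H](c3ccc(O)cc3)O4)cc1)CC2=O | target

## Step count and risks

Total step count: 12. Longest linear sequence: 10 steps (steps 1-5 and 8-12); steps 6 and 7 form the side branch.

**Step 10 (twofold ring closure).** The trifluoroacetic acid released may protonate O1 of the still open left arm. The 4-aryloxy-stabilised benzylic C2-O1 bond could then ionise as fast as the mixed anhydride acylates, eroding the configuration at C2 or ending in C-benzylation of ring A. The more crowded ring A'' may also close slowly and force a longer acid exposure.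

The fallback sets out from 20 and comes back at 22. It generates the electrophile by halide abstraction in an acid-free medium instead of by anhydride exchange:
- 1-Chloro-N,N,2-trimethylpropenylamine (CH2Cl2, 0 °C, neutral) converts 20 into the (S,S)-bis(acid chloride) F1.
- Silver triflate at -78 °C, in the presence of 2,6-di-tert-butyl-4-methylpyridine, turns F1 into the (S,S)-bis(acyl triflate) F2.
- F2 acylates both phloroglucinol-type rings without a Lewis acid, and the hindered pyridine takes up the two ring protons.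

**Step 4 (first Mitsunobu etherification).** The 4-aryloxy group may let the oxyphosphonium intermediate ionise, so that substitution leaks through an ion pair with partial loss of configuration at C2. Proton loss alpha to the ester may also dehydrate the activated carbinol.

The fallback sets out from 4, 8 and 1 and comes back at 9. The C2-O1 ether is made while ring B is electron-poor, and the diaryl ether is installed afterwards:
- Commercial 4-bromobenzonitrile F3 undergoes the Blaise reaction with 4 to give tert-butyl 3-(4-bromophenyl)-3-oxopropanoate F4.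
- Transfer hydrogenation as in step 3 gives tert-butyl (3R)-3-(4-bromophenyl)-3-hydroxypropanoate F5.
- Mitsunobu reaction with 8 gives tert-butyl (3S)-3-(4-bromophenyl)-3-(3,5-dimethoxyphenoxy)propanoate F6.
- Palladium-catalysed borylation (tetrahydroxydiboron, XPhos-Pd-G2, KOAc, EtOH, 80 °C) gives the corresponding (S)-arylboronic acid F7.
- Chan-Lam-Evans coupling of F7 with the hindered phenol 1 (Cu(OAc)2, pyridine, 4 Å sieves, air, CH2Cl2, rt) gives 9.

**Step 5 (borylation/oxidation on the chiral ether).** Prolonged heating of the beta-aryloxy ester with acetate may start retro-oxa-Michael loss of the ring A phenol. The electron-rich aryl-palladium species may be reduced instead of borylated. The very electron-rich 4-aryloxyphenol may also be oxidised further by peroxide.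

The fallback sets out from 3 and comes back at 11. The oxygen is introduced on the robust achiral nitrile and carried as a silyl ether:
- Compound 3 is borylated to the pinacol boronate F8 and oxidised to 4-(4-hydroxy-2,6-dimethoxyphenoxy)benzonitrile F9.
- TBSCl/imidazole gives the silyl ether F10.
- The Blaise reaction with 4 gives the beta-keto ester F11.
- Transfer hydrogenation as in step 3 gives the (R)-carbinol F12.
- Mitsunobu reaction with 8 gives the (S)-aryl ether F13.
- TBAF buffered with acetic acid (THF, 0 °C) releases 11.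

## Further compounds

F1 | step 10 | (S,S)-bis(acid chloride) of 20 | COc1cc(OC)cc(O[C@H](c2ccc(Oc3c(OC)cc(O[C@H](c4ccc(OC(C)=O)cc4)CC(=O)Cl)cc3OC)cc2)CC(=O)Cl)c1
F2 | step 10 | (S,S)-bis(acyl triflate) of 20 | COc1cc(OC)cc(O[C@H](c2ccc(Oc3c(OC)cc(O[C@H](c4ccc(OC(C)=O)cc4)CC(=O)OS(=O)(=O)C(F)(F)F)cc3OC)cc2)CC(=O)OS(=O)(=O)C(F)(F)F)c1
F3 | step 4 | 4-bromobenzonitrile (commercial) | N#Cc1ccc(Br)cc1
F4 | step 4 | tert-butyl 3-(4-bromophenyl)-3-oxopropanoate | CC(C)(C)OC(=O)CC(=O)c1ccc(Br)cc1
F5 | step 4 | tert-butyl (3R)-3-(4-bromophenyl)-3-hydroxypropanoate | CC(C)(C)OC(=O)C[C@@H](O)c1ccc(Br)cc1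
F6 | step 4 | tert-butyl (3S)-3-(4-bromophenyl)-3-(3,5-dimethoxyphenoxy)propanoate | COc1cc(OC)cc(O[C@H](c2ccc(Br)cc2)CC(=O)OC(C)(C)C)c1
F7 | step 4 | 4-[(1S)-3-tert-butoxy-1-(3,5-dimethoxyphenoxy)-3-oxopropyl]phenylboronic acid | COc1cc(OC)cc(O[C@H](c2ccc(B(O)O)cc2)CC(=O)OC(C)(C)C)c1
F8 | step 5 | pinacol boronate of 3 (Bpin in place of Br) | N#Cc1ccc(Oc2c(OC)cc(B3OC(C)(C)C(C)(C)O3)cc2OC)cc1
F9 | step 5 | 4-(4-hydroxy-2,6-dimethoxyphenoxy)benzonitrile | N#Cc1ccc(Oc2c(OC)cc(O)cc2OC)cc1
F10 | step 5 | 4-[4-(tert-butyldimethylsilyloxy)-2,6-dimethoxyphenoxy]benzonitrile | N#Cc1ccc(Oc2c(OC)cc(O[Si](C)(C)C(C)(C)C)cc2OC)cc1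
F11 | step 5 | tert-butyl 3-{4-[4-(tert-butyldimethylsilyloxy)-2,6-dimethoxyphenoxy]phenyl}-3-oxopropanoate | CC(C)(C)OC(=O)CC(=O)c1ccc(Oc2c(OC)cc(O[Si](C)(C)C(C)(C)C)cc2OC)cc1
F12 | step 5 | tert-butyl (3R)-3-{4-[4-(tert-butyldimethylsilyloxy)-2,6-dimethoxyphenoxy]phenyl}-3-hydroxypropanoate | CC(C)(C)OC(=O)C[C@@H](O)c1ccc(Oc2c(OC)cc(O[Si](C)(C)C(C)(C)C)cc2OC)cc1
F13 | step 5 | tert-butyl (3S)-3-{4-[4-(tert-butyldimethylsilyloxy)-2,6-dimethoxyphenoxy]phenyl}-3-(3,5-dimethoxyphenoxy)propanoate | COc1cc(OC)cc(O[C@H](c2ccc(Oc3c(OC)cc(O[Si](C)(C)C(C)(C)C)cc3OC)cc2)CC(=O)OC(C)(C)C)c1
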